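**Retrosynthetic overview**
- The target is reached by site-selective O8 methacryloylation of the 8,9-diol, which comes from an 8,9-acetonide of the complete ring system.
- The ten-membered carbocycle and the cis-fused α-methylene-γ-lactone are formed together by one intramolecular allylboration (C6–C7 bond) of a furanone Z-enal carrying a 2-alkoxycarbonyl allylboronate, under chiral Brønsted acid catalysis.
- The 3(2H)-furanone and the Z-enal both come from a 2-alkynyl-3-methylfuran (oxidative opening to the Z-ene-dione, then γ-hydroxy-ynone cyclisation); the allylboronate comes from a Morita–Baylis–Hillman adduct.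
- C10 is set by Felkin–Anh addition of a furyl acetylide to a methyl ketone; C8 and C9 are set first, by an amino-acid-catalysed syn-aldol of hydroxyacetone with ethyl glyoxylate.
- Ring order: dioxolane (protecting group), then furanone, then the ten-membered carbocycle and γ-lactone in one step.

Assumption: the five achiral building blocks marked as starting materials below are taken as commercially available; atom labels C1–C15 and O6, O8, O9, O10 follow germacrane numbering of the target.

**Step 1**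
Reactants: 1 hydroxyacetone; 2 ethyl glyoxylate
Product: 3 ethyl (2R,3R)-2,3-dihydroxy-4-oxopentanoate
Conditions: O-tert-butyl-L-threonine (20 mol %), NMP, 4 °C, 48 h (1 in 5-fold excess)
Reagents that add atoms: none
Why: Direct asymmetric syn-aldol by primary-amine enamine catalysis: hydroxyacetone forms the hydrogen-bonded Z-enamine at its hydroxylated carbon and adds to the non-enolisable, highly electrophilic aldehyde to give the syn (threo) diol; the L-configured catalyst is expected to give the (2R,3R) isomer (the D-series gives the mirror-image syn diols), which fixes C8 and C9.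

**Step 2**
Reactants: 3 ethyl (2R,3R)-2,3-dihydroxy-4-oxopentanoate
Product: 4 ethyl (4R,5R)-5-acetyl-2,2-dimethyl-1,3-dioxolane-4-carboxylate
Conditions: 2,2-dimethoxypropane, PPTS (cat.), acetone, rt
Reagents that add atoms: 2,2-dimethoxypropane COC(C)(C)OC
Why: Acid-catalysed transketalisation of the threo diol gives the trans-dioxolane (the thermodynamic isomer, so no epimerisation), which blocks O8/O9 and later prevents lactol or lactone formation with the C10 hydroxyl.

**Step 3**
Reactants: 5 3-methylfuran-2-carbaldehyde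
Product: 6 2-ethynyl-3-methylfuran
Conditions: dimethyl (1-diazo-2-oxopropyl)phosphonate, K2CO3, MeOH, 0 °C to rt
Reagents that add atoms: dimethyl (1-diazo-2-oxopropyl)phosphonate CC(=O)C(=[N+]=[N-])P(=O)(OC)OC
Why: Ohira–Bestmann (Seyferth–Gilbert) homologation turns the aldehyde into the terminal alkyne under mild base that the furan tolerates.

**Step 4**
Reactants: 4 ethyl (4R,5R)-5-acetyl-2,2-dimethyl-1,3-dioxolane-4-carboxylate; 6 2-ethynyl-3-methylfuran
Product: 8 ethyl (4R,5R)-5-[(2S)-2-hydroxy-4-(3-methylfuran-2-yl)but-3-yn-2-yl]-2,2-dimethyl-1,3-dioxolane-4-carboxylate, via lithium (3-methylfuran-2-yl)acetylide 7 (not isolated)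
Conditions: n-BuLi, THF, −78 °C; then 4, −78 °C; H2O quench
Reagents that add atoms: none
Why: 1,2-Addition of the lithium acetylide to the ketone (faster than to the ester at −78 °C) under polar Felkin–Anh control, attack anti to the dioxolane C–O bond of the α-carbon, gives the 9,10-anti arrangement and so sets C10 (expected dr about 4:1 or better, minor epimer removed by chromatography).

**Step 5**
Reactants: 8 ethyl (4R,5R)-5-[(2S)-2-hydroxy-4-(3-methylfuran-2-yl)but-3-yn-2-yl]-2,2-dimethyl-1,3-dioxolane-4-carboxylate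
Product: 9 (4R,5R)-5-[(2S)-2-hydroxy-4-(3-methylfuran-2-yl)but-3-yn-2-yl]-2,2-dimethyl-1,3-dioxolane-4-carbaldehyde
Conditions: i-Bu2AlH (2.2 equiv), CH2Cl2, −78 °C; aq. potassium sodium tartrate
Reagents that add atoms: none
Why: Partial reduction of an α-alkoxy ester through the stable tetrahedral aluminate at −78 °C (the first equivalent deprotonates the tertiary alcohol); the trans-dioxolane keeps the γ-hydroxy aldehyde open.

**Step 6**
Reactants: 9 (4R,5R)-5-[(2S)-2-hydroxy-4-(3-methylfuran-2-yl)but-3-yn-2-yl]-2,2-dimethyl-1,3-dioxolane-4-carbaldehyde; 10 methyl acrylate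
Product: 11 methyl 2-{hydroxy[(4S,5R)-5-[(2S)-2-hydroxy-4-(3-methylfuran-2-yl)but-3-yn-2-yl]-2,2-dimethyl-1,3-dioxolan-4-yl]methyl}prop-2-enoate (both carbinol epimers)
Conditions: DABCO (1 equiv), 1,4-dioxane–H2O 1:1, rt
Reagents that add atoms: none
Why: Morita–Baylis–Hillman reaction, fast for α-alkoxy aldehydes; it forms the C7–C11 bond, and the new carbinol centre is unimportant because it becomes sp2 in step 8.

**Step 7**
Reactants: 11 methyl 2-{hydroxy[(4S,5R)-5-[(2S)-2-hydroxy-4-(3-methylfuran-2-yl)but-3-yn-2-yl]-2,2-dimethyl-1,3-dioxolan-4-yl]methyl}prop-2-enoate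
Product: 12 methyl 2-{acetoxy[(4S,5R)-5-[(2S)-2-hydroxy-4-(3-methylfuran-2-yl)but-3-yn-2-yl]-2,2-dimethyl-1,3-dioxolan-4-yl]methyl}prop-2-enoate
Conditions: Ac2O, pyridine, DMAP (cat.), CH2Cl2, 0 °C
Reagents that add atoms: acetic anhydride CC(=O)OC(C)=O
Why: Acyl transfer to the secondary allylic alcohol is much faster than to the hindered tertiary propargylic alcohol, which stays free.

**Step 8**
Reactants: 12 methyl 2-{acetoxy[(4S,5R)-5-[(2S)-2-hydroxy-4-(3-methylfuran-2-yl)but-3-yn-2-yl]-2,2-dimethyl-1,3-dioxolan-4-yl]methyl}prop-2-enoate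
Product: 13 methyl (2E)-3-[(4S,5R)-5-[(2S)-2-hydroxy-4-(3-methylfuran-2-yl)but-3-yn-2-yl]-2,2-dimethyl-1,3-dioxolan-4-yl]-2-[(4,4,5,5-tetramethyl-1,3,2-dioxaborolan-2-yl)methyl]prop-2-enoate
Conditions: B2pin2, Pd2(dba)3 (2.5 mol %, zerovalent palladium), DMSO, 40 °C
Reagents that add atoms: bis(pinacolato)diboron CC1(C)OB(OC1(C)C)B1OC(C)(C)C(C)(C)O1
Why: Miyaura-type allylic borylation through the π-allylpalladium acetate gives the linear 2-alkoxycarbonyl allylboronate with the favoured geometry (C8 cis to CH2Bpin, trans to the ester), which is the geometry needed for the syn adduct in step 10.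

**Step 9**
Reactants: 13 methyl (2E)-3-[(4S,5R)-5-[(2S)-2-hydroxy-4-(3-methylfuran-2-yl)but-3-yn-2-yl]-2,2-dimethyl-1,3-dioxolan-4-yl]-2-[(4,4,5,5-tetramethyl-1,3,2-dioxaborolan-2-yl)methyl]prop-2-enoate
Product: 15 methyl (2E)-3-[(4S,5R)-2,2-dimethyl-5-[(2R)-2-methyl-3-oxo-5-[(2Z)-4-oxobut-2-en-2-yl]-2,3-dihydrofuran-2-yl]-1,3-dioxolan-4-yl]-2-[(4,4,5,5-tetramethyl-1,3,2-dioxaborolan-2-yl)methyl]prop-2-enoate, via Z-ynenedione aldehyde 14 (not isolated)
Conditions: DMDO (1.1 equiv), acetone, −40 to 0 °C; evaporate; then (4-CF3C6H4)3PAuCl / AgOTf (5 mol % each), toluene, rt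
Reagents that add atoms: dimethyldioxirane CC1(C)OO1; water O
Why: Dimethyldioxirane epoxidises only the electron-rich furan, which opens to the cis-ene-dione (Z geometry inherited from the ring), and cationic gold then turns the γ-hydroxy ynone into the 3(2H)-furanone by alkyne hydration next to C10 and cyclodehydration (water is taken up and given back, a net isomerisation).

**Step 10**
Reactants: 15 methyl (2E)-3-[(4S,5R)-2,2-dimethyl-5-[(2R)-2-methyl-3-oxo-5-[(2Z)-4-oxobut-2-en-2-yl]-2,3-dihydrofuran-2-yl]-1,3-dioxolan-4-yl]-2-[(4,4,5,5-tetramethyl-1,3,2-dioxaborolan-2-yl)methyl]prop-2-enoate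
Product: 17 (6S,7S,8S,9R,10R)-8,9-(isopropylidenedioxy)-1-oxo-3,10-epoxygermacra-2,4Z,11(13)-trien-12,6-olide, via macrocyclic pinacol borate 16 (not isolated)
Conditions: (R)-3,3'-bis(2,4,6-triisopropylphenyl)-1,1'-binaphthyl-2,2'-diyl N-triflylphosphoramide (20 mol %), 4 Å MS, toluene, slow addition to 1 mM, 40 °C
Reagents that add atoms: none
Why: Proposed new method: a macrocyclising, chiral-Brønsted-acid-catalysed allylboration in which the acid hydrogen-bonds a pinacol oxygen (raising boron Lewis acidity) and holds the formyl hydrogen, so that C6 and C7 join in a closed six-membered chair (type 1 allylation); the boronate geometry puts C8 axial and gives the syn adduct, whose borate closes onto the methyl ester to the cis-lactone; 1,3-allylic strain keeps H8 in the alkene plane so that C6 adds anti to the C8–C9 bond (the extended arrangement that the short C6-to-C9 tether of the oxa-bridged ring is expected to need), giving 7S, and the (R)-acid directs attack to the Re face of the aldehyde, giving 6S, so catalyst and substrate are matched; the closest known reactions are chiral phosphoric acid-catalysed allylboration of aldehydes with allyl pinacolboronates and acid-catalysed additions of 2-alkoxycarbonyl allylboronates to aldehydes that give α-methylene-γ-butyrolactones, neither of which has been shown in a ring-closing mode or with chiral acid control of a γ-substituted 2-alkoxycarbonyl allylboronate.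

**Step 11**
Reactants: 17 (6S,7S,8S,9R,10R)-8,9-(isopropylidenedioxy)-1-oxo-3,10-epoxygermacra-2,4Z,11(13)-trien-12,6-olide
Product: 18 (6S,7R,8S,9R,10R)-8,9-dihydroxy-1-oxo-3,10-epoxygermacra-2,4Z,11(13)-trien-12,6-olide
Conditions: TFA–H2O 9:1, 0 °C
Reagents that add atoms: none
Why: Acid hydrolysis of the isopropylidene acetal; the furanone, the α-methylene lactone and the diene are stable to cold aqueous acid and no stereocentre is touched (the C7 descriptor changes only through CIP priorities).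

**Step 12**
Reactants: 18 (6S,7R,8S,9R,10R)-8,9-dihydroxy-1-oxo-3,10-epoxygermacra-2,4Z,11(13)-trien-12,6-olide; 19 methacrylic anhydride
Product: 20 (6S,7S,8S,9R,10R)-9-hydroxy-8-(methacryloyloxy)-1-oxo-3,10-epoxygermacra-2,4Z,11(13)-trien-12,6-olide (target, CNP0252578.4)
Conditions: 19 (1.1 equiv), Et3N, DMAP (10 mol %), CH2Cl2, −30 °C
Reagents that add atoms: none
Why: DMAP-catalysed acyl transfer (Steglich-type) should favour O8, because O9 is neopentyl-like (next to quaternary C10) and hydrogen-bonded to the furanone carbonyl, so one equivalent of anhydride at low temperature is expected to give the 8-ester.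

**Compound list**
1 | hydroxyacetone (1-hydroxypropan-2-one) | CC(=O)CO | starting material
2 | ethyl glyoxylate (ethyl 2-oxoacetate) | CCOC(=O)C=O | starting material
3 | ethyl (2R,3R)-2,3-dihydroxy-4-oxopentanoate | CC(=O)[C@H](O)[C@@H](O)C(=O)OCC | intermediate
4 | ethyl (4R,5R)-5-acetyl-2,2-dimethyl-1,3-dioxolane-4-carboxylate | CC(=O)[C@@H]1OC(C)(C)O[C@H]1C(=O)OCC | intermediate
5 | 3-methylfuran-2-carbaldehyde | Cc1ccoc1C=O | starting material
6 | 2-ethynyl-3-methylfuran | Cc1ccoc1C#C | intermediate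
7 | lithium (3-methylfuran-2-yl)acetylide | Cc1ccoc1C#C[Li] | intermediate (not isolated)
8 | ethyl (4R,5R)-5-[(2S)-2-hydroxy-4-(3-methylfuran-2-yl)but-3-yn-2-yl]-2,2-dimethyl-1,3-dioxolane-4-carboxylate | Cc1ccoc1C#C[C@](C)(O)[C@@H]1OC(C)(C)O[C@H]1C(=O)OCC | intermediate
9 | (4R,5R)-5-[(2S)-2-hydroxy-4-(3-methylfuran-2-yl)but-3-yn-2-yl]-2,2-dimethyl-1,3-dioxolane-4-carbaldehyde | Cc1ccoc1C#C[C@](C)(O)[C@@H]1OC(C)(C)O[C@H]1C=O | intermediate
10 | methyl acrylate | C=CC(=O)OC | starting material
11 | methyl 2-{hydroxy[(4S,5R)-5-[(2S)-2-hydroxy-4-(3-methylfuran-2-yl)but-3-yn-2-yl]-2,2-dimethyl-1,3-dioxolan-4-yl]methyl}prop-2-enoate (both carbinol epimers) | Cc1ccoc1C#C[C@](C)(O)[C@@H]1OC(C)(C)O[C@H]1C(O)C(=C)C(=O)OC | intermediate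
12 | methyl 2-{acetoxy[(4S,5R)-5-[(2S)-2-hydroxy-4-(3-methylfuran-2-yl)but-3-yn-2-yl]-2,2-dimethyl-1,3-dioxolan-4-yl]methyl}prop-2-enoate (both epimers) | Cc1ccoc1C#C[C@](C)(O)[C@@H]1OC(C)(C)O[C@H]1C(OC(C)=O)C(=C)C(=O)OC | intermediate
13 | methyl (2E)-3-[(4S,5R)-5-[(2S)-2-hydroxy-4-(3-methylfuran-2-yl)but-3-yn-2-yl]-2,2-dimethyl-1,3-dioxolan-4-yl]-2-[(4,4,5,5-tetramethyl-1,3,2-dioxaborolan-2-yl)methyl]prop-2-enoate | Cc1ccoc1C#C[C@](C)(O)[C@@H]1OC(C)(C)O[C@H]1/C=C(\CB1OC(C)(C)C(C)(C)O1)C(=O)OC | intermediate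
14 | methyl (2E)-3-[(4S,5R)-5-[(2S,6Z)-2-hydroxy-6-methyl-5,8-dioxooct-6-en-3-yn-2-yl]-2,2-dimethyl-1,3-dioxolan-4-yl]-2-[(4,4,5,5-tetramethyl-1,3,2-dioxaborolan-2-yl)methyl]prop-2-enoate | O=C/C=C(/C)C(=O)C#C[C@](C)(O)[C@@H]1OC(C)(C)O[C@H]1/C=C(\CB1OC(C)(C)C(C)(C)O1)C(=O)OC | intermediate (not isolated)
15 | methyl (2E)-3-[(4S,5R)-2,2-dimethyl-5-[(2R)-2-methyl-3-oxo-5-[(2Z)-4-oxobut-2-en-2-yl]-2,3-dihydrofuran-2-yl]-1,3-dioxolan-4-yl]-2-[(4,4,5,5-tetramethyl-1,3,2-dioxaborolan-2-yl)methyl]prop-2-enoate | O=C/C=C(/C)C1=CC(=O)[C@](C)(O1)[C@@H]1OC(C)(C)O[C@H]1/C=C(\CB1OC(C)(C)C(C)(C)O1)C(=O)OC | intermediate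
16 | methyl (6S,7S,8S,9R,10R)-8,9-(isopropylidenedioxy)-1-oxo-6-[(4,4,5,5-tetramethyl-1,3,2-dioxaborolan-2-yl)oxy]-3,10-epoxygermacra-2,4Z,11(13)-trien-12-oate | COC(=O)C(=C)[C@H]1[C@@H](OB2OC(C)(C)C(C)(C)O2)/C=C(/C)C2=CC(=O)[C@](C)(O2)[C@@H]2OC(C)(C)O[C@@H]12 | intermediate (not isolated)
17 | (6S,7S,8S,9R,10R)-8,9-(isopropylidenedioxy)-1-oxo-3,10-epoxygermacra-2,4Z,11(13)-trien-12,6-olide | CC1(C)O[C@H]2[C@H]3C(=C)C(=O)O[C@H]3/C=C(/C)C3=CC(=O)[C@](C)(O3)[C@@H]2O1 | intermediate
18 | (6S,7R,8S,9R,10R)-8,9-dihydroxy-1-oxo-3,10-epoxygermacra-2,4Z,11(13)-trien-12,6-olide | O[C@H]1[C@H]2C(=C)C(=O)O[C@H]2/C=C(/C)C2=CC(=O)[C@](C)(O2)[C@@H]1O | intermediate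
19 | methacrylic anhydride | CC(=C)C(=O)OC(=O)C(C)=C | starting material
20 | (6S,7S,8S,9R,10R)-9-hydroxy-8-(methacryloyloxy)-1-oxo-3,10-epoxygermacra-2,4Z,11(13)-trien-12,6-olide | C=C(C)C(=O)O[C@H]1[C@H]2C(=C)C(=O)O[C@H]2/C=C(/C)C2=CC(=O)[C@](C)(O2)[C@@H]1O | target

**Step count**
Total: 12 steps. Longest linear sequence: 11 steps (steps 1, 2 and 4 to 12); step 3 is a one-step branch.

**Three steps most likely to fail**

Step 10 (the proposed new step). The ring may not close, or the ring-constrained transition state may give the wrong C7 epimer; the sense of induction of the (R)-acid is assigned by analogy and the (S)-acid is the first thing to try if it proves mismatched. The fallback is a metal-mediated Barbier ring closure, which is known chemistry: indium allylations with (Z)-2-(bromomethyl)alk-2-enoates are syn-selective and give cis-α-methylene-γ-butyrolactones, and intramolecular Barbier closure of ten-membered germacranolide rings is established. It sets out from 11: MsCl and Et3N in CH2Cl2 at −20 °C, then LiBr in acetone, give by SN2' displacement the (Z)-allylic bromide F1. DMDO and then silver-free (Ph3P)AuNTf2 in toluene give, through the ynenedione aldehyde bromide F2, the furanone enal bromide F3. Indium powder in THF–H2O at high dilution closes the ring to the macrocyclic hydroxy ester F4, which lactonises with catalytic camphorsulfonic acid and comes back to the route at 17.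

Step 9. The Z-enal of 14 and 15 may isomerise or decompose under the gold/silver conditions. The fallback inverts the order of the two ring closures so that the aldehyde is consumed before any gold is used. It sets out from crude 14, which is submitted directly to the conditions of step 10 to give, via the pinacol borate F5, the ten-membered hydroxy-ynone lactone F6. The gold-catalysed γ-hydroxy-ynone cyclisation is then run on F6, which carries no aldehyde, and comes back to the route at 17.

Step 12. Direct acylation may give mixtures of the 8- and 9-esters, or the ester may migrate. The fallback hands regiocontrol to a tin acetal, a known method for monoacylation of vicinal diols. It sets out from 18: Bu2SnO in toluene at 80 °C over 4 Å MS gives the dibutylstannylene acetal F7, which reacts with methacryloyl chloride (1.0 equiv, 0 °C) at the less hindered tin-bound oxygen O8 and, after aqueous work-up, comes back to the route at 20.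

**Further compounds**
F1 | step 10 | methyl (2Z)-2-(bromomethyl)-3-[(4S,5R)-5-[(2S)-2-hydroxy-4-(3-methylfuran-2-yl)but-3-yn-2-yl]-2,2-dimethyl-1,3-dioxolan-4-yl]prop-2-enoate | Cc1ccoc1C#C[C@](C)(O)[C@@H]1OC(C)(C)O[C@H]1/C=C(\CBr)C(=O)OC
F2 | step 10 | methyl (2Z)-2-(bromomethyl)-3-[(4S,5R)-5-[(2S,6Z)-2-hydroxy-6-methyl-5,8-dioxooct-6-en-3-yn-2-yl]-2,2-dimethyl-1,3-dioxolan-4-yl]prop-2-enoate | O=C/C=C(/C)C(=O)C#C[C@](C)(O)[C@@H]1OC(C)(C)O[C@H]1/C=C(\CBr)C(=O)OC
F3 | step 10 | methyl (2Z)-2-(bromomethyl)-3-[(4S,5R)-2,2-dimethyl-5-[(2R)-2-methyl-3-oxo-5-[(2Z)-4-oxobut-2-en-2-yl]-2,3-dihydrofuran-2-yl]-1,3-dioxolan-4-yl]prop-2-enoate | O=C/C=C(/C)C1=CC(=O)[C@](C)(O1)[C@@H]1OC(C)(C)O[C@H]1/C=C(\CBr)C(=O)OC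
F4 | step 10 | methyl (6S,7S,8S,9R,10R)-6-hydroxy-8,9-(isopropylidenedioxy)-1-oxo-3,10-epoxygermacra-2,4Z,11(13)-trien-12-oate | COC(=O)C(=C)[C@H]1[C@@H](O)/C=C(/C)C2=CC(=O)[C@](C)(O2)[C@@H]2OC(C)(C)O[C@@H]12
F5 | step 9 | methyl (6S,7S,8S,9R,10S)-10-hydroxy-8,9-(isopropylidenedioxy)-3-oxo-6-[(4,4,5,5-tetramethyl-1,3,2-dioxaborolan-2-yl)oxy]germacra-4Z,11(13)-dien-1-yn-12-oate | COC(=O)C(=C)[C@H]1[C@@H](OB2OC(C)(C)C(C)(C)O2)/C=C(/C)C(=O)C#C[C@](C)(O)[C@@H]2OC(C)(C)O[C@@H]12
F6 | step 9 | (6S,7S,8S,9R,10S)-10-hydroxy-8,9-(isopropylidenedioxy)-3-oxogermacra-4Z,11(13)-dien-1-yn-12,6-olide | CC1(C)O[C@H]2[C@H]3C(=C)C(=O)O[C@H]3/C=C(/C)C(=O)C#C[C@](C)(O)[C@@H]2O1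
F7 | step 12 | 8,9-O-(dibutylstannylene) acetal of (6S,7R,8S,9R,10R)-8,9-dihydroxy-1-oxo-3,10-epoxygermacra-2,4Z,11(13)-trien-12,6-olide | CCCC[Sn]1(CCCC)O[C@H]2[C@H]3C(=C)C(=O)O[C@H]3/C=C(/C)C3=CC(=O)[C@](C)(O3)[C@@H]2O1
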